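Ring B is not coupled to ring A but grown on its oxygen. The ring A phenol is O-alkylated with a 4-haloacetoacetate, and the derived 1,3-bis(silyloxy)diene is condensed with malonaldehyde bis(dimethyl acetal). That one operation forms C1'–C2' and C4'–C5' and closes ring B as a 3-aryloxysalicylate. It exploits the contiguous C1'(OAr)–C6'(OH)–C5'(Br) edge of ring B, which maps onto C4–C3–C2 of the acetoacetate, while C2'–C3'–C4' comes from the symmetric three-carbon dielectrophile. The ester on C5' marks the site of the later ipso-bromodecarboxylation. The precursor is 1-methoxy-1,3-bis(trimethylsilyloxy)-4-(2,3,5-tribromo-6-methoxyphenoxy)buta-1,3-diene.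

Key step: step 6

Remark on numbering: ring A is the tribromo-methoxy ring. Ring B is the phenol ring, numbered C1' (OAr), C2' (H), C3' (Br), C4' (H), C5' (Br), C6' (OH).

Remark on stereochemistry: the target has no stereocentre. The alkene geometry of 8 and 9 and the stereocentres of 11 and 12 are not controlled and vanish on aromatisation.

Assumption: compounds 1, 6 and 10 are purchased.

Step 1
Reactants: 1 3,5-dibromo-2-hydroxybenzaldehyde
Product: 2 3,5-dibromo-2-methoxybenzaldehyde
Conditions: MeI, K2CO3, DMF, 20 °C
Reagents that add atoms: iodomethane, CI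
Why: Williamson ether synthesis, in which the acidic, carbonate-generated phenoxide is methylated by SN2 on iodomethane.

Step 2
Reactants: 2 3,5-dibromo-2-methoxybenzaldehyde
Product: 4 3,5-dibromo-2-methoxyphenol, via 3,5-dibromo-2-methoxyphenyl formate 3 (not isolated)
Conditions: mCPBA, CH2Cl2, 0 → 40 °C; NaHCO3/Na2S2O3 wash; then Et3N (cat.), MeOH, 20 °C
Reagents that add atoms: mCPBA, OOC(=O)c1cccc(Cl)c1
Why: Baeyer–Villiger (Dakin-type) oxidation, in which the ortho-alkoxyaryl group should migrate in preference to hydrogen in the Criegee adduct, followed by base-catalysed methanolysis of the labile aryl formate.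

Step 3
Reactants: 4 3,5-dibromo-2-methoxyphenol
Product: 5 2,3,5-tribromo-6-methoxyphenol
Conditions: NBS (1.0 equiv), iPr2NH (0.1 equiv), CH2Cl2, 0 °C
Reagents that add atoms: N-bromosuccinimide, O=C1CCC(=O)N1Br
Why: Amine-mediated ortho-selective electrophilic bromination of a phenol, in which the hydrogen-bonded N-bromoamine should deliver bromine to the only free ortho position while the para position is shielded by its two flanking bromines.

Step 4
Reactants: 5 2,3,5-tribromo-6-methoxyphenol; 6 methyl 4-chloro-3-oxobutanoate
Product: 7 methyl 3-oxo-4-(2,3,5-tribromo-6-methoxyphenoxy)butanoate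
Conditions: K2CO3 (1.0 equiv), NaI (0.1 equiv), DMF, 20 → 50 °C
Reagents that add atoms: none
Why: Williamson-type SN2 displacement at the α-chloroketone carbon with Finkelstein catalysis; the polybrominated phenol is expected to be much more acidic than the β-ketoester, so one equivalent of carbonate should give only the phenoxide, which attacks the activated primary halide without enolising the ketoester and without any metal touching a C–Br bond.

Step 5
Reactants: 7 methyl 3-oxo-4-(2,3,5-tribromo-6-methoxyphenoxy)butanoate
Product: 9 1-methoxy-4-(2,3,5-tribromo-6-methoxyphenoxy)-1,3-bis(trimethylsilyloxy)buta-1,3-diene, via methyl 3-(trimethylsilyloxy)-4-(2,3,5-tribromo-6-methoxyphenoxy)but-2-enoate 8 (not isolated)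
Conditions: Me3SiOTf (2.2 equiv), Et3N (2.6 equiv), Et2O, 0 → 20 °C; salt layer removed, crude diene used directly
Reagents that add atoms: trimethylsilyl trifluoromethanesulfonate, C[Si](C)(C)OS(=O)(=O)C(F)(F)F
Why: Soft double enolisation and O-silylation of a β-ketoester to its 1,3-bis(silyl enol ether), first at C2 to give 8 and then at the C4 methylene activated by the ketone and the aryloxy group; the amine base avoids lithium amides, which could metalate the ring A C–H flanked by two bromines.

Step 6
Reactants: 9 1-methoxy-4-(2,3,5-tribromo-6-methoxyphenoxy)-1,3-bis(trimethylsilyloxy)buta-1,3-diene; 10 1,1,3,3-tetramethoxypropane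
Product: 13 methyl 2-hydroxy-3-(2,3,5-tribromo-6-methoxyphenoxy)benzoate, via open-chain Mukaiyama adduct 11 (not isolated), via dimethoxycyclohexanone ester 12 (not isolated)
Conditions: Me3SiOTf (0.3 equiv), CH2Cl2, −78 → 20 °C; then 10% aq HCl
Reagents that add atoms: none
Why: Me3SiOTf ionises one acetal terminus of 10 to an oxocarbenium ion, which is attacked by the terminal, aryloxy-bearing C4 of diene 9 in a Mukaiyama-type addition that forms C1'–C2' and leaves the silyl ketene acetal of 11 intact. Ionisation of the second acetal then lets the ketene acetal carbon C2 attack intramolecularly, forming C4'–C5' and closing ring B as cyclohexanone 12 in a 6-(enolexo)-exo-trig closure. Two acid-promoted β-eliminations of methanol and enolisation aromatise 12, so the former ketone oxygen ends as the free C6' hydroxyl, distinct from the ring A methyl ether, with the ester on C5'. The closest known reaction type is the Lewis acid mediated formal [3+3] cyclocondensation of 1,3-bis(silyloxy)-1,3-dienes with malonaldehyde acetals and related 1,3-dielectrophiles to give salicylates. The stereocentres of 11 and 12 are erased on aromatisation, so none needs control. Only chemoselectivity is required: the dielectrophile is symmetric, so no regiochemical question arises, and the order of bond formation (C4 before C2) is secured by the higher nucleophilicity of the diene terminus.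

Step 7
Reactants: 13 methyl 2-hydroxy-3-(2,3,5-tribromo-6-methoxyphenoxy)benzoate
Product: 14 2-hydroxy-3-(2,3,5-tribromo-6-methoxyphenoxy)benzoic acid
Conditions: LiOH (4 equiv), THF–MeOH–H2O, 50 °C; then 1 M HCl
Reagents that add atoms: lithium hydroxide, [Li+].[OH-]
Why: Saponification (acyl-oxygen ester hydrolysis), to which the aryl bromides, the diaryl ether and the methyl ether should be inert.

Step 8
Reactants: 14 2-hydroxy-3-(2,3,5-tribromo-6-methoxyphenoxy)benzoic acid
Product: 16 2,4-dibromo-6-(2,3,5-tribromo-6-methoxyphenoxy)phenol, via 5-bromo-2-hydroxy-3-(2,3,5-tribromo-6-methoxyphenoxy)benzoic acid 15 (not isolated)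
Conditions: Br2 (2.1 equiv), NaOAc, AcOH–H2O, 20 → 45 °C; then aq Na2S2O3
Reagents that add atoms: bromine, BrBr
Why: Phenol-directed electrophilic aromatic bromination, in which the first bromine should enter para to the hydroxyl (C3') to give 15 and the second should attack ipso at the carboxyl-bearing ortho carbon (C5') with loss of CO2 (bromodecarboxylation of a salicylic acid), ring A being deactivated by its three bromines.

Compound list
1 | 3,5-dibromo-2-hydroxybenzaldehyde (3,5-dibromosalicylaldehyde) | O=Cc1cc(Br)cc(Br)c1O | starting material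
2 | 3,5-dibromo-2-methoxybenzaldehyde | COc1c(Br)cc(Br)cc1C=O | intermediate
3 | 3,5-dibromo-2-methoxyphenyl formate | COc1c(Br)cc(Br)cc1OC=O | intermediate (not isolated)
4 | 3,5-dibromo-2-methoxyphenol | COc1c(Br)cc(Br)cc1O | intermediate
5 | 2,3,5-tribromo-6-methoxyphenol | COc1c(Br)cc(Br)c(Br)c1O | intermediate
6 | methyl 4-chloro-3-oxobutanoate (methyl 4-chloroacetoacetate) | COC(=O)CC(=O)CCl | starting material
7 | methyl 3-oxo-4-(2,3,5-tribromo-6-methoxyphenoxy)butanoate | COC(=O)CC(=O)COc1c(OC)c(Br)cc(Br)c1Br | intermediate
8 | methyl 3-(trimethylsilyloxy)-4-(2,3,5-tribromo-6-methoxyphenoxy)but-2-enoate (alkene geometry undefined) | COC(=O)C=C(COc1c(OC)c(Br)cc(Br)c1Br)O[Si](C)(C)C | intermediate (not isolated)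
9 | 1-methoxy-4-(2,3,5-tribromo-6-methoxyphenoxy)-1,3-bis(trimethylsilyloxy)buta-1,3-diene (drawn 1Z,3Z; geometry not controlled) | CO/C(O[Si](C)(C)C)=C/C(O[Si](C)(C)C)=C/Oc1c(OC)c(Br)cc(Br)c1Br | intermediate
10 | 1,1,3,3-tetramethoxypropane | COC(OC)CC(OC)OC | starting material
11 | 1,5,7,7-tetramethoxy-4-(2,3,5-tribromo-6-methoxyphenoxy)-1-(trimethylsilyloxy)hept-1-en-3-one (open-chain Mukaiyama adduct, stereoisomer mixture) | COC(O[Si](C)(C)C)=CC(=O)C(Oc1c(OC)c(Br)cc(Br)c1Br)C(OC)CC(OC)OC | intermediate (not isolated)
12 | methyl 4,6-dimethoxy-2-oxo-3-(2,3,5-tribromo-6-methoxyphenoxy)cyclohexane-1-carboxylate (stereoisomer mixture) | COC(=O)C1C(=O)C(Oc2c(OC)c(Br)cc(Br)c2Br)C(OC)CC1OC | intermediate (not isolated)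
13 | methyl 2-hydroxy-3-(2,3,5-tribromo-6-methoxyphenoxy)benzoate | COC(=O)c1cccc(Oc2c(OC)c(Br)cc(Br)c2Br)c1O | intermediate
14 | 2-hydroxy-3-(2,3,5-tribromo-6-methoxyphenoxy)benzoic acid | O=C(O)c1cccc(Oc2c(OC)c(Br)cc(Br)c2Br)c1O | intermediate
15 | 5-bromo-2-hydroxy-3-(2,3,5-tribromo-6-methoxyphenoxy)benzoic acid | O=C(O)c1cc(Br)cc(Oc2c(OC)c(Br)cc(Br)c2Br)c1O | intermediate (not isolated)
16 | 2,4-dibromo-6-(2,3,5-tribromo-6-methoxyphenoxy)phenol | COc1c(Br)cc(Br)c(Br)c1Oc1cc(Br)cc(Br)c1O | target

Total step count: 8
Longest linear sequence: 8 steps (from 1 to 16; 6 and 10 enter as purchased partners)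

Steps most likely to fail

Step 6 (key cyclocondensation). The first Mukaiyama addition may be slow at the diene terminus, which carries a bulky 2,6-disubstituted aryloxy group. Desilylation of the diene back to 7, or condensation stopping before full aromatisation, could then take over. The fallback also covers loss of silyl groups from the moisture-sensitive diene of step 5. It sets out from phenol 5 and returns at 13, forming the diaryl ether by nucleophilic aromatic substitution instead of building ring B. Phenol 5 and purchased methyl 3-fluoro-2-nitrobenzoate (K2CO3, DMF, 80 °C) should give methyl 2-nitro-3-(2,3,5-tribromo-6-methoxyphenoxy)benzoate F1. Reduction with iron powder and NH4Cl in aqueous ethanol, which spares aryl bromides, should give methyl 2-amino-3-(2,3,5-tribromo-6-methoxyphenoxy)benzoate F2. Diazotisation (NaNO2, aqueous H2SO4, 0 °C) would give 2-(methoxycarbonyl)-6-(2,3,5-tribromo-6-methoxyphenoxy)benzenediazonium hydrogensulfate F3, which on warming in dilute H2SO4 should hydrolyse to salicylate 13. Both positions of ring A ortho to the ether oxygen are substituted, so cyclisation of the diazonium ion to a dibenzofuran is blocked.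

Step 4 (O-alkylation with the chloroacetoacetate). Substitution by the hindered, weakly nucleophilic phenoxide may be slow enough for base-induced self-condensation of the chloroketoester to consume the electrophile. The fallback sets out from 5 and returns at 7, building the ketoester by acylation. Phenol 5 and methyl bromoacetate (K2CO3, acetone, reflux) should give methyl 2-(2,3,5-tribromo-6-methoxyphenoxy)acetate F4. A crossed Claisen condensation with the lithium enolate of methyl acetate (MeOAc, LiN(SiMe3)2, 2.2 equiv, THF, −78 °C; then aqueous NH4Cl) should then give 7. The silylamide base is too weak to metalate ring A.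

Step 8 (bromodecarboxylation). The sequence may stall after the para bromination if ipso attack at the carboxyl-bearing carbon is slow in the partly organic medium. Forcing it could start bromination elsewhere. The fallback sets out from 14 and returns at 16, removing the carboxyl group before any bromination. Protodecarboxylation of 14 (Ag2CO3 (cat.), AcOH, DMSO, 120 °C) should give 2-(2,3,5-tribromo-6-methoxyphenoxy)phenol F5. Ordinary bromination of this phenol (Br2, 2.0 equiv, AcOH, 20 °C) should place bromine para and ortho to the hydroxyl and give 16.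

Further compounds
F1 | step 6 | methyl 2-nitro-3-(2,3,5-tribromo-6-methoxyphenoxy)benzoate | COC(=O)c1cccc(Oc2c(OC)c(Br)cc(Br)c2Br)c1[N+](=O)[O-]
F2 | step 6 | methyl 2-amino-3-(2,3,5-tribromo-6-methoxyphenoxy)benzoate | COC(=O)c1cccc(Oc2c(OC)c(Br)cc(Br)c2Br)c1N
F3 | step 6 | 2-(methoxycarbonyl)-6-(2,3,5-tribromo-6-methoxyphenoxy)benzenediazonium hydrogensulfate | COC(=O)c1cccc(Oc2c(OC)c(Br)cc(Br)c2Br)c1[N+]#N.OS(=O)(=O)[O-]
F4 | step 4 | methyl 2-(2,3,5-tribromo-6-methoxyphenoxy)acetate | COC(=O)COc1c(OC)c(Br)cc(Br)c1Br
F5 | step 8 | 2-(2,3,5-tribromo-6-methoxyphenoxy)phenol | COc1c(Br)cc(Br)c(Br)c1Oc1ccccc1O
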